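The cyclohexanone ring (C1–C5, C10; eremophilane numbering) carries its carbonyl at C2, one carbon removed from the ring-fusion carbon C10, where no enone cycloaddition can place it. The ring is therefore made first as a cyclopentanone (C2, C3, C4, C5, C10): (S)-3,4-dimethylcyclopent-2-enone undergoes a Diels–Alder reaction across C5=C10 that sets C5, C9 and C10, and a β-oxido carbenoid then inserts C1 between C2 and C10 with retention at C10. This one operation enlarges the ring and moves the carbonyl into its final position. Hydroxyl-directed epoxidation and trans-diaxial isopropenyl opening complete C7–C9 before double tigloylation.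

Key step: step 7

Remarks on the chemistry:
- Atom labels are eremophilane labels: C1–C5 and C10 form the ketone ring (C2 = carbonyl, C4 and C5 carry methyl groups), C5–C10 form the second ring (C7 isopropenyl, C8 and C9 ester carbons, C10 ring-fusion CH).
- Both enantiomers of 4-(tert-butyldimethylsilyloxy)cyclopent-2-enone are assumed to be commercially available; the (S)-enantiomer is used.
- Carbinol 9 is used as the mixture of epimers at the new carbinol carbon, since this carbon becomes the sp2 carbonyl carbon in step 7.

Step 1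
Reactants: 1 (S)-4-(tert-butyldimethylsilyloxy)cyclopent-2-en-1-one
Product: 3 (S)-4-methylcyclopent-2-en-1-one, via trans-3-methyl-4-silyloxycyclopentanone 2 (not isolated)
Conditions: MeLi (2.2 equiv), CuI (1.1 equiv), Et2O, 0 → −78 °C; add 1; aq. NH4Cl; then DBU, CH2Cl2, −20 °C (short contact, cold work-up, volatile product)
Reagents that add atoms: lithium dimethylcuprate, [Li+].C[Cu-]C (made in the flask from methyllithium, [Li]C, and CuI)
Why: Gilman cuprate 1,4-addition occurs anti to the C4 silyloxy group, and E1cB loss of silanolate from the β-silyloxy ketone then relocates the enone so that the methyl-bearing carbon becomes the C4 stereocentre (conjugate addition–elimination with chirality transfer).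

Step 2
Reactants: 3 (S)-4-methylcyclopent-2-en-1-one
Product: 4 (3R,4S)-3,4-dimethyl-1-(trimethylsilyloxy)cyclopent-1-ene
Conditions: Me2CuLi (from MeLi, CuI), TMSCl, Et3N, Et2O/THF, −78 °C
Reagents that add atoms: lithium dimethylcuprate, [Li+].C[Cu-]C; chlorotrimethylsilane, C[Si](C)(C)Cl
Why: TMSCl-accelerated cuprate conjugate addition anti to the existing methyl group, with trapping of the regiodefined enolate as its silyl enol ether; the new C3 centre is transient and is removed in step 3.

Step 3
Reactants: 4 (3R,4S)-3,4-dimethyl-1-(trimethylsilyloxy)cyclopent-1-ene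
Product: 5 (S)-3,4-dimethylcyclopent-2-en-1-one
Conditions: Pd(OAc)2 (1.05 equiv), MeCN, rt
Reagents that add atoms: none
Why: Saegusa–Ito dehydrogenation, in which the palladium enolate can undergo β-hydride elimination only towards C3, so the enone is restored with the C4 stereocentre untouched.

Step 4
Reactants: 6 (E)-but-2-enal (crotonaldehyde)
Product: 7 (E)-1-(tert-butyldimethylsilyloxy)buta-1,3-diene
Conditions: TBSOTf, Et3N, Et2O, 0 °C → rt
Reagents that add atoms: tert-butyldimethylsilyl triflate, CC(C)(C)[Si](C)(C)OS(=O)(=O)C(F)(F)F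
Why: Silyl dienol ether formation by O-silylation and γ-deprotonation of the enal, which should give the (E)-1-silyloxydiene.

Step 5
Reactants: 5 (S)-3,4-dimethylcyclopent-2-en-1-one; 7 (E)-1-(tert-butyldimethylsilyloxy)buta-1,3-diene
Product: 8 (3S,3aR,7R,7aS)-7-(tert-butyldimethylsilyloxy)-3,3a-dimethyl-2,3,3a,4,7,7a-hexahydro-1H-inden-1-one (cis-fused)
Conditions: 7 (3 equiv), CH2Cl2, BHT (trace), 13 kbar, 40 °C
Reagents that add atoms: none
Why: High-pressure Diels–Alder reaction of a β,β-disubstituted enone: the nucleophilic diene terminus bonds to the β-carbon C5 ("ortho" regiochemistry), suprafacial addition anti to the C4 methyl sets the cis-fusion at C5 and C10, and the endo transition state places the C9 silyloxy group cis to the C10–C2 bond.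

Step 6
Reactants: 8 (3S,3aR,7R,7aS)-7-(tert-butyldimethylsilyloxy)-3,3a-dimethyl-2,3,3a,4,7,7a-hexahydro-1H-inden-1-one
Product: 9 (3S,3aR,7R,7aS)-1-(dibromomethyl)-7-(tert-butyldimethylsilyloxy)-3,3a-dimethyl-2,3,3a,4,7,7a-hexahydro-1H-inden-1-ol (epimers at C1)
Conditions: CH2Br2, LDA, THF, −78 °C; then 8, −78 °C; AcOH quench at −78 °C
Reagents that add atoms: dibromomethane, BrCBr (as dibromomethyllithium)
Why: 1,2-Addition of the preformed, weakly basic carbenoid LiCHBr2 to the ketone at −78 °C should outpace enolisation and β-elimination of the C9 silyloxy group (carbenoid addition to a ketone).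

Step 7
Reactants: 9 (3S,3aR,7R,7aS)-1-(dibromomethyl)-7-(tert-butyldimethylsilyloxy)-3,3a-dimethyl-2,3,3a,4,7,7a-hexahydro-1H-inden-1-ol
Product: 12 (4S,4aR,8R,8aS)-8-(tert-butyldimethylsilyloxy)-4,4a-dimethyl-3,4,4a,5,8,8a-hexahydronaphthalen-2(1H)-one, via β-oxido carbenoid 10 (not isolated), via lithium enolate 11 (not isolated)
Conditions: n-BuLi (2.3 equiv), THF, −78 °C → 0 °C; aq. NH4Cl
Reagents that add atoms: none
Why: The first equivalent of n-BuLi deprotonates the hydroxyl and the second performs bromine–lithium exchange to give the β-oxido carbenoid 10, in which a ring C–C bond migrates from the carbinol carbon C2 to the carbenoid carbon (the future C1) with loss of LiBr, giving the ring-enlarged enolate 11 that is protonated on work-up. The closest known reaction type is the β-oxido carbenoid (dibromomethyllithium) one-carbon homologation of cyclic ketones. No ring is closed: the five-membered ring C2–C3–C4–C5–C10 becomes the six-membered ring by a 1,2-shift that inserts C1 between C2 and C10. No new stereocentre is formed, and C10 keeps its configuration because the concerted 1,2-shift proceeds with retention at the migrating carbon, so the cis ring fusion from step 5 is carried over. The step needs migration of the tertiary C10 rather than the C3 methylene, which is secured by the preference of the more substituted α-carbon to migrate to the electron-poor carbenoid carbon. The silyl ether and the C7=C8 alkene are inert to these conditions, and the C2 carbonyl ends up γ to the C9 oxygen, so β-elimination is no longer possible.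

Step 8
Reactants: 12 (4S,4aR,8R,8aS)-8-(tert-butyldimethylsilyloxy)-4,4a-dimethyl-3,4,4a,5,8,8a-hexahydronaphthalen-2(1H)-one
Product: 13 the C2 ethylene ketal (1,3-dioxolane) of 12, other centres unchanged
Conditions: 1,2-bis(trimethylsilyloxy)ethane, TMSOTf (5 mol%), CH2Cl2, −78 → −20 °C; pyridine quench
Reagents that add atoms: 1,2-bis(trimethylsilyloxy)ethane, C[Si](C)(C)OCCO[Si](C)(C)C
Why: Noyori ketalisation under aprotic conditions leaves the allylic silyl ether and the alkene untouched and masks the ketone against the Grignard reagent of step 11.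

Step 9
Reactants: 13 ethylene ketal of 12
Product: 14 the C9 allylic alcohol: ethylene ketal of (4S,4aR,8R,8aS)-8-hydroxy-4,4a-dimethyl-3,4,4a,5,8,8a-hexahydronaphthalen-2(1H)-one
Conditions: TBAF, THF, 0 °C → rt
Reagents that add atoms: none
Why: Fluoride cleavage of the silyl ether frees the C9 hydroxyl that directs the epoxidation.

Step 10
Reactants: 14 C9 allylic alcohol ketal
Product: 15 the 7,8-epoxide of 14 with the epoxide oxygen cis to the C9 hydroxyl
Conditions: VO(acac)2 (5 mol%), t-BuOOH, CH2Cl2, 0 °C → rt
Reagents that add atoms: tert-butyl hydroperoxide, CC(C)(C)OO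
Why: Vanadium-catalysed hydroxyl-directed epoxidation delivers oxygen to C7=C8 from the face of the C9 hydroxyl, which should give the syn epoxy alcohol.

Step 11
Reactants: 15 syn-7,8-epoxy-9-hydroxy ketal
Product: 17 (4S,5R,7R,8R,9S,10S)-8,9-dihydroxyeremophil-11-en-2-one, via diol ketal 16 (not isolated)
Conditions: isopropenylmagnesium bromide (5 equiv), CuI (0.5 equiv), THF, −30 → 0 °C; then 1 M HCl, THF, rt
Reagents that add atoms: isopropenylmagnesium bromide, C=C(C)[Mg]Br; water, O
Why: Copper-catalysed Grignard opening of the epoxide by SN2 attack with inversion at C7, the carbon remote from the C9 alkoxide and reached by trans-diaxial (Fürst–Plattner) opening, sets the isopropenyl group trans to the C8 oxygen, and aqueous acid then hydrolyses the dioxolane.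

Step 12
Reactants: 17 (4S,5R,7R,8R,9S,10S)-8,9-dihydroxyeremophil-11-en-2-one
Product: 18 (4S,5R,7R,8R,9S,10S)-8,9-bis[(E)-2-methylbut-2-enoyloxy]eremophil-11-en-2-one (target)
Conditions: tigloyl chloride (4 equiv), DMAP, Et3N, CH2Cl2, 0 → 40 °C
Reagents that add atoms: (E)-2-methylbut-2-enoyl chloride (tigloyl chloride), ClC(=O)/C(C)=C/C
Why: DMAP-catalysed acylation of both secondary hydroxyls with the acid chloride; the (E)-tigloyl group is the stable isomer and no stereocentre is touched.

Compound list
1 | (S)-4-(tert-butyldimethylsilyloxy)cyclopent-2-en-1-one | O=C1C=C[C@@H](O[Si](C)(C)C(C)(C)C)C1 | starting material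
2 | (3S,4S)-4-(tert-butyldimethylsilyloxy)-3-methylcyclopentan-1-one (trans) | O=C1C[C@H](C)[C@@H](O[Si](C)(C)C(C)(C)C)C1 | intermediate
3 | (S)-4-methylcyclopent-2-en-1-one | O=C1C[C@H](C)C=C1 | intermediate
4 | (3R,4S)-3,4-dimethyl-1-(trimethylsilyloxy)cyclopent-1-ene (trans-dimethyl) | C[C@H]1C=C(O[Si](C)(C)C)C[C@@H]1C | intermediate
5 | (S)-3,4-dimethylcyclopent-2-en-1-one | CC1=CC(=O)C[C@@H]1C | intermediate
6 | (E)-but-2-enal (crotonaldehyde) | C/C=C/C=O | starting material
7 | (E)-1-(tert-butyldimethylsilyloxy)buta-1,3-diene | C=C/C=C/O[Si](C)(C)C(C)(C)C | intermediate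
8 | (3S,3aR,7R,7aS)-7-(tert-butyldimethylsilyloxy)-3,3a-dimethyl-2,3,3a,4,7,7a-hexahydro-1H-inden-1-one (cis-fused; methyls cis; silyloxy cis to the C10–C2 bond) | C1=CC[C@@]2(C)[C@H](C(=O)C[C@@H]2C)[C@@H]1O[Si](C)(C)C(C)(C)C | intermediate
9 | (3S,3aR,7R,7aS)-1-(dibromomethyl)-7-(tert-butyldimethylsilyloxy)-3,3a-dimethyl-2,3,3a,4,7,7a-hexahydro-1H-inden-1-ol (epimers at C1) | C1=CC[C@@]2(C)[C@H](C(O)(C(Br)Br)C[C@@H]2C)[C@@H]1O[Si](C)(C)C(C)(C)C | intermediate
10 | dilithio β-oxido carbenoid of 9 (O–Li and C(Br)–Li) | C1=CC[C@@]2(C)[C@H](C(O[Li])(C(Br)[Li])C[C@@H]2C)[C@@H]1O[Si](C)(C)C(C)(C)C | intermediate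
11 | lithium C1=C2 enolate of 12 | C1=CC[C@@]2(C)[C@H](C=C(O[Li])C[C@@H]2C)[C@@H]1O[Si](C)(C)C(C)(C)C | intermediate
12 | (4S,4aR,8R,8aS)-8-(tert-butyldimethylsilyloxy)-4,4a-dimethyl-3,4,4a,5,8,8a-hexahydronaphthalen-2(1H)-one (cis-fused) | C1=CC[C@@]2(C)[C@H](CC(=O)C[C@@H]2C)[C@@H]1O[Si](C)(C)C(C)(C)C | intermediate
13 | C2 ethylene ketal (1,3-dioxolane) of 12 | C1=CC[C@@]2(C)[C@H](CC3(OCCO3)C[C@@H]2C)[C@@H]1O[Si](C)(C)C(C)(C)C | intermediate
14 | C2 ethylene ketal of (4S,4aR,8R,8aS)-8-hydroxy-4,4a-dimethyl-3,4,4a,5,8,8a-hexahydronaphthalen-2(1H)-one | C1=CC[C@@]2(C)[C@H](CC3(OCCO3)C[C@@H]2C)[C@@H]1O | intermediate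
15 | 7,8-epoxide of 14, epoxide oxygen cis to the C9 hydroxyl | [C@@H]12C[C@@]3(C)[C@H](CC4(OCCO4)C[C@@H]3C)[C@H](O)[C@@H]1O2 | intermediate
16 | C2 ethylene ketal of (4S,5R,7R,8R,9S,10S)-8,9-dihydroxyeremophil-11-en-2-one | C=C(C)[C@H]1C[C@@]2(C)[C@H](CC3(OCCO3)C[C@@H]2C)[C@H](O)[C@@H]1O | intermediate
17 | (4S,5R,7R,8R,9S,10S)-8,9-dihydroxyeremophil-11-en-2-one | C=C(C)[C@H]1C[C@@]2(C)[C@H](CC(=O)C[C@@H]2C)[C@H](O)[C@@H]1O | intermediate
18 | (4S,5R,7R,8R,9S,10S)-8,9-bis[(E)-2-methylbut-2-enoyloxy]eremophil-11-en-2-one | C=C(C)[C@H]1C[C@@]2(C)[C@H](CC(=O)C[C@@H]2C)[C@H](OC(=O)/C(C)=C/C)[C@@H]1OC(=O)/C(C)=C/C | target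

Total step count: 12. Longest linear sequence: 11 steps (steps 1–3 and 5–12); step 4 is a one-step side branch.

Steps most likely to fail

1. Step 5 (Diels–Alder). The β,β-disubstituted enone may react too slowly even at 13 kbar, so that diene polymerisation or loss of the silyl group competes, and endo/exo control at C9 may be incomplete. Fallback, from 5 back to 8: bromine is added to 5 (Br2, CH2Cl2, 0 °C) to give 2,3-dibromo-3,4-dimethylcyclopentanone F1. Triethylamine then eliminates HBr to (S)-2-bromo-3,4-dimethylcyclopent-2-en-1-one F2, a more electron-poor and more reactive dienophile. Cycloaddition of F2 with 7 (toluene, 80 °C) should give the angular bromide F3 with the same regiochemistry and facial sense. Bu3SnH/AIBN (benzene, 80 °C) then removes bromine by hydrogen-atom transfer to the C10 radical from the convex face, which gives the cis-fused ketone 8.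

2. Step 7 (key step). Migration of the C3 methylene instead of C10 would give the regioisomeric decalinone, and premature protonation or decomposition of the carbenoid would lower the yield. The addition in step 6 may also suffer from enolisation of the hindered ketone. Fallback, from 8 back to 12, replacing steps 6 and 7: phenylselenomethyllithium (from bis(phenylseleno)methane and n-BuLi, THF, −78 °C) is added to 8 to give the β-hydroxy selenide F4. Se-methylation (MeOTf, CH2Cl2) and mild base then trigger a cationic semipinacol 1,2-shift with loss of methyl phenyl selenide. In this shift the tertiary C10 migrates by its higher migratory aptitude and with retention, giving 12.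

3. Step 11 (epoxide opening). Attack at C8 instead of C7, or a conformer that disfavours trans-diaxial attack at C7 on the face that carries the C5 methyl, would give the wrong regioisomer or slow opening with elimination to an allylic alcohol.

Further compounds
F1 | step 5 | (4S)-2,3-dibromo-3,4-dimethylcyclopentan-1-one (mixture at C2 and C3) | CC1(Br)C(Br)C(=O)C[C@@H]1C
F2 | step 5 | (S)-2-bromo-3,4-dimethylcyclopent-2-en-1-one | CC1=C(Br)C(=O)C[C@@H]1C
F3 | step 5 | 7a-bromo analogue of 8 (bromine at the ring-fusion carbon C10, cis-fused) | C1=CC[C@@]2(C)[C@](Br)(C(=O)C[C@@H]2C)[C@@H]1O[Si](C)(C)C(C)(C)C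
F4 | step 7 | 1-(phenylselanylmethyl) carbinol of 8 (epimers at the carbinol carbon) | C1=CC[C@@]2(C)[C@H](C(O)(C[Se]c3ccccc3)C[C@@H]2C)[C@@H]1O[Si](C)(C)C(C)(C)C
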